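**Plan**
1. Target: two identical 3-alkyl-2-hydroxy-5-methoxy-6-methyl-1,4-benzoquinone rings (ring atoms C1–C6) joined at C3 by a (CH2)14 chain; it has no stereocentre.
2. Enabling feature: in each ring C1(=O)–C2(OH)–C3(chain)–C4(=O) is the four-carbon unit of a squarate and C5(OMe)=C6(Me) is a two-carbon enol ether, so each hexasubstituted, tetraoxygenated ring equals a cyclobutenone plus an alkenyl group.
3. Retrosynthesis: cut C4–C5 in both rings (electrocyclic ring expansion), then C1–C6 in both rings (alkenyllithium addition to a cyclobutenedione), then the two C3–CH2 bonds (chain di-Grignard reagent onto two molecules of di-tert-butyl squarate).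
4. Forward: the chain is joined to two squarate units first, the two methoxypropenyl groups are added next, and both six-membered rings close in one heating step; oxidation and tert-butyl cleavage finish.
5. The tert-butyl ether marks the C2 oxygen that must end as hydroxyl; the C5 methoxy arrives with the alkenyl group, so the two are never confused.
6. Stereochemistry: none to set; the carbinol centres and the enol ether geometry of the intermediates are erased when the rings aromatize.

Key step: step 7

Assumption: the dehydrobromination that makes 2-bromo-1-methoxyprop-1-ene is taken to favour the isomer with bromine cis to methoxy (the Z bromide), by analogy with the parent 1-bromo-2-alkoxyethenes, and fractional distillation is taken to remove the other isomer. Only this geometry gives a lithium reagent stabilized by O–Li coordination; the geometry itself is lost on aromatization.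

**Route**

Step 1
Reactants: 1 squaric acid
Product: 2 disilver squarate
Conditions: AgNO3 (2 equiv), H2O, rt, dark; filter, wash, dry in vacuo
Reagents that add atoms: silver nitrate, [Ag+].[O-][N+](=O)[O-]
Why: Squaric acid is a strong diprotic acid and its disilver salt is sparingly soluble, so simple salt metathesis in water should precipitate it (salt formation).

Step 2
Reactants: 2 disilver squarate
Product: 3 di-tert-butyl squarate
Conditions: t-BuCl (excess), Et2O, rt, dark; filter off AgCl
Reagents that add atoms: tert-butyl chloride, CC(C)(C)Cl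
Why: Silver-assisted SN1 O-alkylation, in which the silver ion abstracts chloride and the squarate oxygen captures the tert-butyl cation, is the classical silver-salt esterification for acid-labile squarate esters.

Step 3
Reactants: 4 tetradecane-1,14-diol
Product: 5 1,14-dibromotetradecane
Conditions: 48% aq. HBr, conc. H2SO4, 100 °C
Reagents that add atoms: hydrogen bromide, Br
Why: Acid-mediated SN2 substitution of both primary hydroxyl groups by bromide (alcohol to alkyl bromide with HBr) is standard for long-chain α,ω-diols.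

Step 4
Reactants: 5 1,14-dibromotetradecane; 3 di-tert-butyl squarate
Product: 10 1,14-bis(2-tert-butoxy-3,4-dioxocyclobut-1-en-1-yl)tetradecane, via tetradecane-1,14-diylbis(magnesium bromide) 6 (not isolated), via bis(bromomagnesium alkoxide) 7 (not isolated), via bis(carbinol trifluoroacetate) 8 (not isolated), via bis(ketal trifluoroacetate) 9 (not isolated)
Conditions: Mg turnings, I2 (cat.), THF, reflux, slow addition of 5; cannulate into 3 (2.5 equiv), THF, –78 to –40 °C; (CF3CO)2O (2.5 equiv), –78 to 0 °C; cold aq. NaHCO3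
Reagents that add atoms: trifluoroacetic anhydride, O=C(OC(=O)C(F)(F)F)C(F)(F)F
Why: Magnesium inserts into both primary C–Br bonds and each Grignard terminus adds 1,2 to one carbonyl of a separate molecule of 3 (two molecules of 3 per molecule of 5), after which O-trifluoroacetylation of the tertiary alkoxides gives 8, a 1,3-acyloxy shift of each allylic ester places the former acyl oxygen of the anhydride on the tert-butoxy-bearing ring carbon next to the ketone (ketal ester 9), and cleavage of 9 at the acyl carbon by aqueous bicarbonate with expulsion of tert-butanol leaves that oxygen as the new ring carbonyl, which is the known squarate 1,2-addition/1,3-carbonyl transposition route to 3-alkoxy-4-alkylcyclobutenediones; the uncontrolled carbinol and ketal centres of 7, 8 and 9 are lost in 10.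

Step 5
Reactants: 11 1-methoxyprop-1-ene (E/Z mixture)
Product: 13 (Z)-2-bromo-1-methoxyprop-1-ene, via 1,2-dibromo-1-methoxypropane 12 (not isolated)
Conditions: Br2, pentane, –78 °C; then PhNEt2, 90 °C; fractional distillation under reduced pressure from the amine salt
Reagents that add atoms: bromine, BrBr
Why: Electrophilic bromine addition to the enol ether gives the α-bromo ether, which ionizes to an oxocarbenium ion and loses the C2 proton to the amine (bromination–dehydrobromination, the standard route to β-bromo enol ethers), with the isomer having Br cis to OMe expected to predominate.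

Step 6
Reactants: 13 (Z)-2-bromo-1-methoxyprop-1-ene; 10 1,14-bis(2-tert-butoxy-3,4-dioxocyclobut-1-en-1-yl)tetradecane
Product: 15 1,14-bis{3-tert-butoxy-4-hydroxy-4-[(Z)-1-methoxyprop-1-en-2-yl]-1-oxocyclobut-2-en-2-yl}tetradecane (mixture of carbinol diastereomers), via [(E)-1-methoxyprop-1-en-2-yl]lithium 14 (not isolated)
Conditions: 13 (2.6 equiv), t-BuLi (5.2 equiv), Et2O, –78 °C; then 10, THF, –78 °C; sat. aq. NH4Cl, –78 to 0 °C; crude product kept cold and free of acid, used directly
Reagents that add atoms: none
Why: Bromine–lithium exchange with two equivalents of t-BuLi gives the alkenyllithium with retention of geometry (Li cis to OMe, held by O–Li coordination against loss of LiOMe), and it adds 1,2 to the ketone-like carbonyl next to the tert-butoxy-bearing carbon and not to the vinylogous ester carbonyl (known regiochemistry of organolithium addition to 3-alkoxy-4-alkylcyclobutenediones); the two new carbinol centres are uncontrolled and are destroyed in step 7.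

Step 7
Reactants: 15 1,14-bis{3-tert-butoxy-4-hydroxy-4-[(Z)-1-methoxyprop-1-en-2-yl]-1-oxocyclobut-2-en-2-yl}tetradecane
Product: 18 1,14-bis(2-tert-butoxy-3,6-dihydroxy-5-methoxy-4-methylphenyl)tetradecane, via bis(dienylketene) 16 (not isolated), via bis(cyclohexadienone) 17 (not isolated)
Conditions: toluene (degassed, 0.01 M), 110 °C, Ar; concentrate and use at once
Reagents that add atoms: none
Why: Heating should open each cyclobutenone by conrotatory 4π cleavage of the bond between the carbonyl carbon and the carbinol carbon, giving the hydroxy-dienylketene 16. A disrotatory 6π electrocyclization then joins the ketene carbon to the methoxy-bearing alkene terminus (quinone bond C4–C5), closing each six-membered carbocycle as the cyclohexa-2,4-dienone 17, which enolizes to the hydroquinone. The closest known reaction type is the thermal ring expansion of 4-alkenyl-4-hydroxycyclobutenones to hydroquinones (Moore rearrangement). No stereocentre is created in the product, since the carbinol centres and the transient CH(OMe) centre of 17 vanish on aromatization. The step needs outward rotation of the hydroxyl so that the alkenyl group ends up cis to the ketene, which the donor character of the hydroxyl secures, while the substitution pattern was already fixed by the regiochemistry of step 6. The sp-hybridized ketene terminus should tolerate the methoxy group on the inside of the Z-alkene, the two ends react independently, and neutral oxygen-free conditions preserve the tert-butyl ethers and the hydroquinones.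

Step 8
Reactants: 18 1,14-bis(2-tert-butoxy-3,6-dihydroxy-5-methoxy-4-methylphenyl)tetradecane
Product: 19 1,14-bis(2-tert-butoxy-5-methoxy-4-methyl-3,6-dioxocyclohexa-1,4-dien-1-yl)tetradecane
Conditions: Ag2O (excess), MgSO4, Et2O, rt
Reagents that add atoms: none
Why: Two-electron oxidation of each p-hydroquinone to the p-quinone by Ag2O under neutral conditions (hydroquinone-to-quinone oxidation) leaves the tert-butyl ethers, the methyl ethers and the saturated chain untouched.

Step 9
Reactants: 19 1,14-bis(2-tert-butoxy-5-methoxy-4-methyl-3,6-dioxocyclohexa-1,4-dien-1-yl)tetradecane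
Product: 20 1,14-bis(2-hydroxy-5-methoxy-4-methyl-3,6-dioxocyclohexa-1,4-dien-1-yl)tetradecane (CNP0278640.0)
Conditions: CF3CO2H, CH2Cl2, 0 °C to rt
Reagents that add atoms: none
Why: Acid-catalysed E1 cleavage of the two tert-butyl vinylogous esters with loss of isobutene (tert-butyl ether deprotection), under which the methyl vinylogous esters are stable, unmasks the one oxygen per ring that must be free hydroxyl.

**Compound list**
1 | squaric acid (3,4-dihydroxycyclobut-3-ene-1,2-dione) | O=C1C(O)=C(O)C1=O | starting material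
2 | disilver squarate | [Ag+].[Ag+].[O-]C1=C([O-])C(=O)C1=O | intermediate
3 | di-tert-butyl squarate (3,4-di-tert-butoxycyclobut-3-ene-1,2-dione) | CC(C)(C)OC1=C(OC(C)(C)C)C(=O)C1=O | intermediate
4 | tetradecane-1,14-diol | OCCCCCCCCCCCCCCO | starting material
5 | 1,14-dibromotetradecane | BrCCCCCCCCCCCCCCBr | intermediate
6 | tetradecane-1,14-diylbis(magnesium bromide) (not isolated) | Br[Mg]CCCCCCCCCCCCCC[Mg]Br | intermediate
7 | bis(bromomagnesium alkoxide) of 1,14-bis(2,3-di-tert-butoxy-1-hydroxy-4-oxocyclobut-2-en-1-yl)tetradecane (diastereomer mixture, not isolated) | CC(C)(C)OC1=C(OC(C)(C)C)C(O[Mg]Br)(CCCCCCCCCCCCCCC2(O[Mg]Br)C(OC(C)(C)C)=C(OC(C)(C)C)C2=O)C1=O | intermediate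
8 | 1,14-bis[2,3-di-tert-butoxy-4-oxo-1-(trifluoroacetoxy)cyclobut-2-en-1-yl]tetradecane, the bis(carbinol trifluoroacetate) (diastereomer mixture, not isolated) | CC(C)(C)OC1=C(OC(C)(C)C)C(OC(=O)C(F)(F)F)(CCCCCCCCCCCCCCC2(OC(=O)C(F)(F)F)C(OC(C)(C)C)=C(OC(C)(C)C)C2=O)C1=O | intermediate
9 | 1,14-bis[2,3-di-tert-butoxy-4-oxo-3-(trifluoroacetoxy)cyclobut-1-en-1-yl]tetradecane, the bis(ketal trifluoroacetate) (diastereomer mixture, not isolated) | CC(C)(C)OC1=C(CCCCCCCCCCCCCCC2=C(OC(C)(C)C)C(OC(C)(C)C)(OC(=O)C(F)(F)F)C2=O)C(=O)C1(OC(C)(C)C)OC(=O)C(F)(F)F | intermediate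
10 | 1,14-bis(2-tert-butoxy-3,4-dioxocyclobut-1-en-1-yl)tetradecane | CC(C)(C)OC1=C(CCCCCCCCCCCCCCC2=C(OC(C)(C)C)C(=O)C2=O)C(=O)C1=O | intermediate
11 | 1-methoxyprop-1-ene (E/Z mixture) | CC=COC | starting material
12 | 1,2-dibromo-1-methoxypropane (diastereomer mixture, not isolated) | COC(Br)C(C)Br | intermediate
13 | (Z)-2-bromo-1-methoxyprop-1-ene | CO/C=C(\Br)C | intermediate
14 | [(E)-1-methoxyprop-1-en-2-yl]lithium (Li cis to OMe; the descriptor differs from that of 13 only because Li ranks below CH3; not isolated) | CO/C=C(\[Li])C | intermediate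
15 | 1,14-bis{3-tert-butoxy-4-hydroxy-4-[(Z)-1-methoxyprop-1-en-2-yl]-1-oxocyclobut-2-en-2-yl}tetradecane (carbinol diastereomer mixture) | CO/C=C(/C)C1(O)C(OC(C)(C)C)=C(CCCCCCCCCCCCCCC2=C(OC(C)(C)C)C(O)(/C(C)=C\OC)C2=O)C1=O | intermediate
16 | 2,17-bis[(1Z,3Z)-1-tert-butoxy-2-hydroxy-4-methoxy-3-methylbuta-1,3-dien-1-yl]octadeca-1,17-diene-1,18-dione, the bis(dienylketene) (not isolated) | CO/C=C(/C)\C(O)=C(OC(C)(C)C)/C(CCCCCCCCCCCCCCC(=C=O)/C(OC(C)(C)C)=C(O)\C(C)=C/OC)=C=O | intermediate
17 | 1,14-bis(2-tert-butoxy-3-hydroxy-5-methoxy-4-methyl-6-oxocyclohexa-1,3-dien-1-yl)tetradecane, the bis(cyclohexadienone) (C5 epimer mixture, not isolated) | COC1C(C)=C(O)C(OC(C)(C)C)=C(CCCCCCCCCCCCCCC2=C(OC(C)(C)C)C(O)=C(C)C(OC)C2=O)C1=O | intermediate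
18 | 1,14-bis(2-tert-butoxy-3,6-dihydroxy-5-methoxy-4-methylphenyl)tetradecane | COc1c(C)c(O)c(OC(C)(C)C)c(CCCCCCCCCCCCCCc2c(O)c(OC)c(C)c(O)c2OC(C)(C)C)c1O | intermediate
19 | 1,14-bis(2-tert-butoxy-5-methoxy-4-methyl-3,6-dioxocyclohexa-1,4-dien-1-yl)tetradecane | COC1=C(C)C(=O)C(OC(C)(C)C)=C(CCCCCCCCCCCCCCC2=C(OC(C)(C)C)C(=O)C(C)=C(OC)C2=O)C1=O | intermediate
20 | 1,14-bis(2-hydroxy-5-methoxy-4-methyl-3,6-dioxocyclohexa-1,4-dien-1-yl)tetradecane (CNP0278640.0) | COC1=C(C)C(=O)C(O)=C(CCCCCCCCCCCCCCC2=C(O)C(=O)C(C)=C(OC)C2=O)C1=O | target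

**Count**
Total steps: 9. Longest linear sequence: 7 steps (steps 1, 2, 4, 6, 7, 8, 9, from squaric acid).

**Steps most likely to fail**

Step 6. The alkenyllithium may lose lithium methoxide by β-elimination (above all any fraction with Li trans to OMe), the twofold addition may stop after one end, and the tertiary allylic carbinol may ionize during the quench. The fallback replaces direct use of the distilled bromide by a purified, storable tin reagent. It sets out from 13: bromine–lithium exchange at –100 °C with immediate Bu3SnCl quench should give tributyl[(Z)-1-methoxyprop-1-en-2-yl]stannane F1, which can be purified on basic alumina and dosed exactly. Tin–lithium exchange with n-BuLi in THF at –78 °C then releases the reagent free of tert-butyl halide by-products, and the route is re-entered at 14, which is added to 10 to give 15.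

Step 4. Wurtz-type coupling and incomplete double magnesium insertion may give mixed chain lengths, and one terminus may add while the other is quenched. The fallback joins the chain at its midpoint after the rings are attached, and sets out from 3. Oct-7-en-1-ylmagnesium bromide F2 (from commercial 8-bromooct-1-ene and Mg) adds to 3 to give bromomagnesium 2,3-di-tert-butoxy-1-(oct-7-en-1-yl)-4-oxocyclobut-2-en-1-olate F3. Trifluoroacetic anhydride converts this to 2,3-di-tert-butoxy-1-(oct-7-en-1-yl)-4-oxocyclobut-2-en-1-yl trifluoroacetate F4, which rearranges by 1,3-acyloxy shift to 1,2-di-tert-butoxy-3-(oct-7-en-1-yl)-4-oxocyclobut-2-en-1-yl trifluoroacetate F5. Aqueous NaHCO3 work-up then gives 3-tert-butoxy-4-(oct-7-en-1-yl)cyclobut-3-ene-1,2-dione F6. Self-metathesis with the second-generation Grubbs catalyst (CH2Cl2, 40 °C, ethene swept out) should give 1,14-bis(2-tert-butoxy-3,4-dioxocyclobut-1-en-1-yl)tetradec-7-ene F7 as an E/Z mixture. Hydrogenation of the disubstituted alkene with H2 and RhCl(PPh3)3, which should leave the tetrasubstituted ring alkene alone, returns to the route at 10.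

Step 7. On heating, the free carbinol may rotate inward and its oxygen may capture the ketene (butenolide formation), the carbinol may ionize, or closure onto the methoxy-bearing terminus may be slow enough for the ketene to be diverted. The fallback masks the hydroxyl as a silyl ether and sets out from 15. Silylation (Me3SiCl, imidazole, DMF, 0 °C) gives 1,14-bis{3-tert-butoxy-4-[(Z)-1-methoxyprop-1-en-2-yl]-1-oxo-4-[(trimethylsilyl)oxy]cyclobut-2-en-2-yl}tetradecane F8. Thermolysis in toluene at 110 °C should pass through 2,17-bis{(1Z,3Z)-1-tert-butoxy-4-methoxy-3-methyl-2-[(trimethylsilyl)oxy]buta-1,3-dien-1-yl}octadeca-1,17-diene-1,18-dione F9 and 1,14-bis{2-tert-butoxy-5-methoxy-4-methyl-6-oxo-3-[(trimethylsilyl)oxy]cyclohexa-1,3-dien-1-yl}tetradecane F10 to 1,14-bis{2-tert-butoxy-6-hydroxy-5-methoxy-4-methyl-3-[(trimethylsilyl)oxy]phenyl}tetradecane F11. The silyloxy group is an outward-rotating donor like hydroxyl but cannot add to the ketene. K2CO3 (cat.) in methanol under argon removes the silyl groups and returns to the route at 18.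

Further compounds
F1 | step 6 | tributyl[(Z)-1-methoxyprop-1-en-2-yl]stannane | CO/C=C(\[Sn](CCCC)(CCCC)CCCC)C
F2 | step 4 | oct-7-en-1-ylmagnesium bromide | C=CCCCCCC[Mg]Br
F3 | step 4 | bromomagnesium 2,3-di-tert-butoxy-1-(oct-7-en-1-yl)-4-oxocyclobut-2-en-1-olate | C=CCCCCCCC1(O[Mg]Br)C(OC(C)(C)C)=C(OC(C)(C)C)C1=O
F4 | step 4 | 2,3-di-tert-butoxy-1-(oct-7-en-1-yl)-4-oxocyclobut-2-en-1-yl trifluoroacetate | C=CCCCCCCC1(OC(=O)C(F)(F)F)C(OC(C)(C)C)=C(OC(C)(C)C)C1=O
F5 | step 4 | 1,2-di-tert-butoxy-3-(oct-7-en-1-yl)-4-oxocyclobut-2-en-1-yl trifluoroacetate | C=CCCCCCCC1=C(OC(C)(C)C)C(OC(C)(C)C)(OC(=O)C(F)(F)F)C1=O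
F6 | step 4 | 3-tert-butoxy-4-(oct-7-en-1-yl)cyclobut-3-ene-1,2-dione | C=CCCCCCCC1=C(OC(C)(C)C)C(=O)C1=O
F7 | step 4 | 1,14-bis(2-tert-butoxy-3,4-dioxocyclobut-1-en-1-yl)tetradec-7-ene (E/Z mixture) | CC(C)(C)OC1=C(CCCCCCC=CCCCCCCC2=C(OC(C)(C)C)C(=O)C2=O)C(=O)C1=O
F8 | step 7 | 1,14-bis{3-tert-butoxy-4-[(Z)-1-methoxyprop-1-en-2-yl]-1-oxo-4-[(trimethylsilyl)oxy]cyclobut-2-en-2-yl}tetradecane | CO/C=C(/C)C1(O[Si](C)(C)C)C(OC(C)(C)C)=C(CCCCCCCCCCCCCCC2=C(OC(C)(C)C)C(O[Si](C)(C)C)(/C(C)=C\OC)C2=O)C1=O
F9 | step 7 | 2,17-bis{(1Z,3Z)-1-tert-butoxy-4-methoxy-3-methyl-2-[(trimethylsilyl)oxy]buta-1,3-dien-1-yl}octadeca-1,17-diene-1,18-dione | CO/C=C(/C)\C(O[Si](C)(C)C)=C(OC(C)(C)C)/C(CCCCCCCCCCCCCCC(=C=O)/C(OC(C)(C)C)=C(O[Si](C)(C)C)\C(C)=C/OC)=C=O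
F10 | step 7 | 1,14-bis{2-tert-butoxy-5-methoxy-4-methyl-6-oxo-3-[(trimethylsilyl)oxy]cyclohexa-1,3-dien-1-yl}tetradecane | COC1C(C)=C(O[Si](C)(C)C)C(OC(C)(C)C)=C(CCCCCCCCCCCCCCC2=C(OC(C)(C)C)C(O[Si](C)(C)C)=C(C)C(OC)C2=O)C1=O
F11 | step 7 | 1,14-bis{2-tert-butoxy-6-hydroxy-5-methoxy-4-methyl-3-[(trimethylsilyl)oxy]phenyl}tetradecane | COc1c(C)c(O[Si](C)(C)C)c(OC(C)(C)C)c(CCCCCCCCCCCCCCc2c(O)c(OC)c(C)c(O[Si](C)(C)C)c2OC(C)(C)C)c1O
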